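## Plan

- **Cuts:** C12 is adjusted last, so the allylic alcohol comes from C12 enone 35. The C1–C10 bond is cut next, then C9–C10, C12–C13 and C7–C8/O7–C19. This leaves fragment 1 (C1–C7 with C13–C16, from neryl acetate), fragment 2 (C8, C9, C17–C19, from a propionate and ethyl glyoxylate) and fragment 3 (C10–C12, C20, from propargyl alcohol).
- **Enabling feature:** C1–C10 is the one bond shared by ring A (C1, C10, C11, C12, C13, C14) and the ten-membered ring (C1 to C10). Without it the carbons form a 14-membered ring. There, quaternary C1 is the terminus of an allyl system (C13=C14), C10 is an alkene carbon within reach, and C11 is flanked by oxygen-bearing C12, so a cation at C11 can be discharged by H12.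
- **Forward order:** the γ-lactone forms first (step 11), the 14-membered ring closes at C9–C10 (step 18), and ring A and the ten-membered ring arise together (step 22).
- **Stereochemistry:**
  - C1 and C2 come from asymmetric epoxidation and invertive opening.
  - C17 and C8 come from an auxiliary aldol, and C8 is carried on by self-regeneration of stereocentres.
  - C7 comes from a closed aldol transition state, and the temporary C12 centre from catalytic alkynylation.
  - C9 comes from chelate-controlled ring closure.
  - C1, C10 and C11 are set in the key step, and the final C12 centre by α-face hydride delivery followed by inversion.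

Key step: step 22

Numbering: briarane numbering is used throughout (C15 on C1, C16 on C5, C18 on C17, C20 on C11, C19 is the lactone carbonyl). β is the face of ring A that carries C15.

Assumption: in step 14 the (S,S)-ProPhenol–zinc catalyst is taken to deliver the alkynyl group to the Si face of enal 22; if its sense of induction is the opposite, the (R,R)-ligand is used.

## Route

Step 1
Reactants: 1 neryl acetate
Product: 2 (2Z,6E)-8-hydroxy-3,7-dimethylocta-2,6-dien-1-yl acetate
Conditions: SeO2 (cat.), t-BuOOH, salicylic acid (cat.), CH2Cl2, rt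
Reagents that add atoms: tert-butyl hydroperoxide, CC(C)(C)OO
Why: Riley allylic oxidation in its catalytic SeO2/t-BuOOH form attacks the electron-richer terminal trisubstituted alkene (C5=C6 is deactivated by the allylic acetate) and, through the ene/[2,3]-sigmatropic sequence, hydroxylates only the E-methyl group, which supplies C14 on an E C1=C2 alkene.

Step 2
Reactants: 2 (2Z,6E)-8-hydroxy-3,7-dimethylocta-2,6-dien-1-yl acetate
Product: 3 (2Z)-5-[(2S,3S)-3-(hydroxymethyl)-3-methyloxiran-2-yl]-3-methylpent-2-en-1-yl acetate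
Conditions: Ti(OiPr)4 (cat.), L-(+)-diethyl tartrate (cat.), t-BuOOH, 4 Å MS, CH2Cl2, −20 °C
Reagents that add atoms: tert-butyl hydroperoxide, CC(C)(C)OO
Why: Sharpless asymmetric epoxidation reacts only at the alkene of the allylic alcohol, and L-(+)-diethyl tartrate directs oxygen to the face that gives the (2S,3S)-epoxy alcohol, so the C1–O bond of the later leaving group is set here (1S) and C2 is prepared for inversion.

Step 3
Reactants: 3 (2Z)-5-[(2S,3S)-3-(hydroxymethyl)-3-methyloxiran-2-yl]-3-methylpent-2-en-1-yl acetate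
Product: 4 (2Z,6R,7S)-6-(benzoyloxy)-7,8-dihydroxy-3,7-dimethyloct-2-en-1-yl acetate
Conditions: Ti(OiPr)4 (1.5 equiv), PhCO2H, CH2Cl2, rt
Reagents that add atoms: benzoic acid, OC(=O)c1ccccc1
Why: In the titanium-mediated opening of 2,3-epoxy alcohols the alkoxide-bound titanium activates the epoxide and the carboxylate attacks the carbon remote from the carbinol (secondary C2, not quaternary C1) in an SN2 manner, which inverts C2 to the 2R configuration of the target and leaves the C1–O bond untouched.

Step 4
Reactants: 4 (2Z,6R,7S)-6-(benzoyloxy)-7,8-dihydroxy-3,7-dimethyloct-2-en-1-yl acetate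
Product: 5 (2Z,6R,7R)-6-(benzoyloxy)-7-hydroxy-3,7-dimethyl-8-oxooct-2-en-1-yl acetate
Conditions: (COCl)2, DMSO, CH2Cl2, −78 °C; Et3N
Reagents that add atoms: none
Why: Swern oxidation turns the only primary alcohol into the aldehyde at −78 °C without the glycol cleavage that hypervalent iodine reagents could cause, and quaternary C1 has no hydrogen through which epimerisation or loss of benzoate could occur.

Step 5
Reactants: 5 (2Z,6R,7R)-6-(benzoyloxy)-7-hydroxy-3,7-dimethyl-8-oxooct-2-en-1-yl acetate
Product: 7 (2Z,6R,7S)-3,7-dimethylnon-2-en-8-yne-1,6,7-triol, via alkynyl diester 6 (not isolated)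
Conditions: dimethyl (1-diazo-2-oxopropyl)phosphonate, K2CO3, MeOH, 0 °C → rt
Reagents that add atoms: dimethyl (1-diazo-2-oxopropyl)phosphonate, CC(=O)C(=[N+]=[N-])P(=O)(OC)OC
Why: Ohira–Bestmann (Seyferth–Gilbert) homologation converts the non-enolisable aldehyde into the terminal alkyne and thereby adds C13, and the same K2CO3/MeOH medium then removes the benzoate and the acetate by transesterification without touching C1 or C2.

Step 6
Reactants: 7 (2Z,6R,7S)-3,7-dimethylnon-2-en-8-yne-1,6,7-triol
Product: 8 (2Z)-5-[(4R,5S)-5-ethynyl-2,2,5-trimethyl-1,3-dioxolan-4-yl]-3-methylpent-2-en-1-ol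
Conditions: 2,2-dimethoxypropane, PPTS (cat.), CH2Cl2, rt; aqueous work-up
Reagents that add atoms: 2,2-dimethoxypropane, COC(C)(C)OC
Why: Acid-catalysed transketalisation closes the five-membered acetonide on the vicinal C1/C2 diol, whereas the mixed ketal formed at the lone primary alcohol falls off on aqueous work-up, and PPTS is too weak to ionise the Z-allylic alcohol.

Step 7
Reactants: 8 (2Z)-5-[(4R,5S)-5-ethynyl-2,2,5-trimethyl-1,3-dioxolan-4-yl]-3-methylpent-2-en-1-ol
Product: 9 (2Z)-5-[(4R,5S)-5-ethynyl-2,2,5-trimethyl-1,3-dioxolan-4-yl]-3-methylpent-2-enal (fragment 1)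
Conditions: MnO2, CH2Cl2, rt
Reagents that add atoms: none
Why: MnO2 oxidises the allylic alcohol under neutral heterogeneous conditions, which are known to convert nerol-type alcohols into the Z-enals without Z/E isomerisation.

Step 8
Reactants: 10 (4R)-4-benzyl-3-propanoyl-1,3-oxazolidin-2-one; 11 ethyl glyoxylate
Product: 13 ethyl (2R,3R)-4-[(4R)-4-benzyl-2-oxo-1,3-oxazolidin-3-yl]-2-hydroxy-3-methyl-4-oxobutanoate, via Z boron enolate 12 (not isolated)
Conditions: Bu2BOTf, Et3N, CH2Cl2, −78 → 0 °C; 11, −78 °C; H2O2, MeOH, pH 7 buffer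
Reagents that add atoms: none
Why: Evans syn-aldol reaction, in which the Z boron enolate reacts through a Zimmerman–Traxler chair on the face away from the benzyl group of the (R)-auxiliary and so sets C17 (R) and C8 (R) in the syn relation found in the target.

Step 9
Reactants: 13 ethyl (2R,3R)-4-[(4R)-4-benzyl-2-oxo-1,3-oxazolidin-3-yl]-2-hydroxy-3-methyl-4-oxobutanoate
Product: 14 (2R,3R)-2-hydroxy-3-methylbutanedioic acid
Conditions: LiOH, H2O2, THF–H2O, 0 °C → rt; Na2SO3; HCl
Reagents that add atoms: lithium hydroxide, [Li+].[OH-]; hydrogen peroxide, OO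
Why: Lithium hydroperoxide cleaves the exocyclic imide carbonyl selectively and the excess LiOH saponifies the activated α-hydroxy ester, both at temperatures at which neither retro-aldol cleavage nor epimerisation of C17 is expected.

Step 10
Reactants: 14 (2R,3R)-2-hydroxy-3-methylbutanedioic acid
Product: 15 (2R)-2-[(2R,4R)-2-tert-butyl-5-oxo-1,3-dioxolan-4-yl]propanoic acid (fragment 2)
Conditions: t-BuCHO, TsOH·H2O (cat.), H2SO4 (cat.), pentane, reflux, water separator; crystallisation
Reagents that add atoms: pivalaldehyde, CC(C)(C)C=O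
Why: Acid-catalysed acetalisation of an α-hydroxy acid with pivalaldehyde gives the five-membered dioxolanone in preference to the six-membered dioxanone of the β-carboxyl group, and the cis isomer (tert-butyl cis to the C17 branch) stores the C8 configuration in the new acetal centre (self-regeneration of stereocentres).

Step 11
Reactants: 15 (2R)-2-[(2R,4R)-2-tert-butyl-5-oxo-1,3-dioxolan-4-yl]propanoic acid; 9 (2Z)-5-[(4R,5S)-5-ethynyl-2,2,5-trimethyl-1,3-dioxolan-4-yl]-3-methylpent-2-enal
Product: 18 spiro dioxolanone γ-lactone (1S,2R,7S,8S,17R; acetal carbon R), via dilithio dianion 16 (not isolated), via hydroxy acid 17 (not isolated)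
Conditions: LiN(SiMe3)2 (2.1 equiv), THF, −78 °C; 9, −78 °C; AcOH; PPTS (cat.), CH2Cl2, rt
Reagents that add atoms: none
Why: Aldol addition of a dioxolanone enolate followed by lactonisation, in which the carboxylate shields C17–H from deprotonation, the aldehyde enters C8 trans to the tert-butyl group (retention at C8), the fixed enolate geometry with the C17 branch cis to OLi leads through a Zimmerman–Traxler chair with C6 equatorial to O7 syn to that branch (7S), and the γ-hydroxy acid closes the only possible five-membered lactone O7–C19.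

Step 12
Reactants: 19 propargyl alcohol
Product: 21 (2E)-3-iodo-2-methylprop-2-en-1-ol, via alkenylalane 20 (not isolated)
Conditions: AlMe3, Cp2ZrCl2 (cat.), CH2Cl2, 0 °C → rt; I2, THF, −30 °C
Reagents that add atoms: trimethylaluminium, C[Al](C)C; iodine, II
Why: Negishi zirconium-catalysed carboalumination adds methyl (C20) and aluminium syn across the alkyne with aluminium at the terminal carbon, and iodinolysis with retention gives the E-iodoalkene that defines the E C10=C11 geometry.

Step 13
Reactants: 21 (2E)-3-iodo-2-methylprop-2-en-1-ol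
Product: 22 (2E)-3-iodo-2-methylprop-2-enal (fragment 3)
Conditions: MnO2, CH2Cl2, rt, dark
Reagents that add atoms: none
Why: MnO2 oxidation of the allylic alcohol gives the non-enolisable enal without touching the C–I bond or the alkene geometry.

Step 14
Reactants: 18 spiro dioxolanone γ-lactone; 22 (2E)-3-iodo-2-methylprop-2-enal
Product: 24 C12 propargylic alcohol (1S,2R,7S,8S,12S,17R; 10E alkenyl iodide), via zinc acetylide 23 (not isolated)
Conditions: ZnMe2, (S,S)-ProPhenol (20 mol %), Ph3P=O (40 mol %), toluene, 0 → 4 °C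
Reagents that add atoms: none
Why: Zinc–ProPhenol-catalysed asymmetric alkynylation, a method developed for α,β-unsaturated aldehydes, adds the mildly nucleophilic zinc acetylide to the Si face of 22 under catalyst control (12S) and leaves both lactone-type carbonyls, the acetonide and the alkenyl iodide untouched.

Step 15
Reactants: 24 C12 propargylic alcohol
Product: 25 C12 triisopropylsilyl ether of 24
Conditions: iPr3SiOTf, 2,6-lutidine, CH2Cl2, −78 → 0 °C
Reagents that add atoms: triisopropylsilyl triflate, CC(C)[Si](OS(=O)(=O)C(F)(F)F)(C(C)C)C(C)C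
Why: Silylation with the triflate and a hindered base protects the only free hydroxyl, and the bulky triisopropylsilyl group is chosen because its oxygen is weakly basic and weakly nucleophilic, survives step 19 and can still leave from an oxocarbenium ion in step 22.

Step 16
Reactants: 25 C12 triisopropylsilyl ether
Product: 26 C8,C9 diol (γ-lactone with tertiary 8-OH and CH2OH as C9; 1S,2R,7S,8R,12S,17R)
Conditions: NaBH4, THF–EtOH, −10 → 0 °C
Reagents that add atoms: none
Why: Borohydride reduction of an activated ester, in which the acylal-type dioxolanone carbonyl is far more electrophilic than the α-branched γ-lactone carbonyl, its ring opens irreversibly with loss of pivalaldehyde, and translactonisation to O9 is held back because it would pass through a strained 2,6-dioxabicyclo[2.2.1]heptane intermediate.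

Step 17
Reactants: 26 C8,C9 diol
Product: 27 C9 aldehyde (α-hydroxy aldehyde; 1S,2R,7S,8S,12S,17R)
Conditions: SO3·pyridine, DMSO, iPr2NEt, CH2Cl2, 0 °C
Reagents that add atoms: none
Why: Parikh–Doering oxidation converts the primary alcohol into the aldehyde under mild activated-DMSO conditions that neither cleave the vicinal diol nor affect the tertiary hydroxyl, and C8 is fully substituted so the aldehyde cannot epimerise.

Step 18
Reactants: 27 C9 aldehyde
Product: 29 14-membered 13-yne 8,9-diol (1,2-acetonide; 12-silyl ether; 1S,2R,7S,8R,9R,12R,17R; 5Z,10E), via alkenylchromium species 28 (not isolated)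
Conditions: CrCl2 (excess), NiCl2 (cat.), DMSO–THF, rt, 2 mM
Reagents that add atoms: none
Why: Nozaki–Hiyama–Kishi macrocyclisation, in which the alkenylchromium reagent formed with retention of the E geometry tolerates lactone, alkyne, silyl ether and free hydroxyl, high dilution favours the 14-membered ring, and addition to the aldehyde chelated through O8 and O9 from the face on which the tether leaves C8 (the C7 side) should give the 9R alcohol.

Step 19
Reactants: 29 14-membered 13-yne 8,9-diol
Product: 30 14-membered 13-yne 1,2,8,9-tetraol (12-silyl ether; 1S,2R,7S,8R,9R,12R,17R)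
Conditions: AcOH–H2O (4:1), 40 °C
Reagents that add atoms: none
Why: Mild acid hydrolysis of the acetonide is carried out while C13–C14 is still an alkyne, so that C1 is only propargylic and does not ionise, and the triisopropylsilyl ether and the lactone are stable to aqueous acetic acid.

Step 20
Reactants: 30 14-membered 13-yne 1,2,8,9-tetraol
Product: 31 14-membered 13-yne 2,9-diacetate (free tertiary 1-OH and 8-OH; 1S,2R,7S,8R,9R,12R,17R)
Conditions: Ac2O, pyridine, DMAP (cat.), CH2Cl2, 0 °C → rt
Reagents that add atoms: acetic anhydride, CC(=O)OC(C)=O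
Why: DMAP-catalysed acetylation distinguishes the two secondary hydroxyls (C2, C9) from the two tertiary ones (C1, C8) on steric grounds, which installs both acetates of the target in one operation and leaves the C1 hydroxyl free as the leaving group.

Step 21
Reactants: 31 14-membered 13-yne 2,9-diacetate
Product: 32 14-membered cembranoid lactone (C1 carbinol; 2,9-diacetate; 8-OH; 12-epi silyl ether; 5Z,10E,13Z; 1S,2R,7S,8R,9R,12S,17R)
Conditions: H2 (1 atm), Pd/CaCO3 poisoned with Pb(OAc)2 (Lindlar catalyst), quinoline, EtOAc, rt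
Reagents that add atoms: none
Why: Lindlar semihydrogenation adds hydrogen syn to the alkyne and stops at the Z C13=C14 alkene, the trisubstituted alkenes being too hindered to compete.

Step 22
Reactants: 32 14-membered cembranoid lactone
Product: 35 bicyclic C12 enone (12-oxo analogue of the target; 1S,2R,7S,8S,9R,10S,11R,17R), via allyl cation 33 (not isolated), via silyloxocarbenium ion 34 (not isolated)
Conditions: TsOH·H2O (10 mol %), (CF3)2CHOH–CH2Cl2 (1:4), −20 → 0 °C, 5 mM
Reagents that add atoms: none
Why: Proposed new method: the acid protonates the free tertiary allylic C1 hydroxyl, water leaves in the strongly ionising, weakly nucleophilic medium to give the Z-configured C1–C14–C13 allyl cation 33, C10 of the C10=C11 alkene bonds to C1 across the ring while H12 migrates to C11 antiperiplanar to the new bond, and the silyloxocarbenium ion 34 so formed passes its silyl group to the released water, which makes the sequence irreversible and leaves the C12 enone. The closest known reaction types are the transannular cation–olefin cyclisations of macrocyclic terpenoid dienes and the semipinacol-terminated Prins–pinacol cyclisation, whereas a transannular version ended by a 1,2-hydride shift from a silyloxy-bearing carbon is not known. Ring A (C1, C10, C11, C12, C13, C14) closes in the 6-endo-trig mode with respect to C10=C11, and the same C1–C10 bond divides the 14-membered ring so that the ten-membered ring (C1 to C10) arises as the remainder and not by a closure of its own. C1 is controlled by the geometry of the allyl cation, in which the small methyl C15 takes the inside position next to C12 and C2 the outside position (allylic 1,3-strain on the Z alkene), together with entry of C10 on the face opposite to the departing water, so that C15 ends trans to H10 (trans ring fusion). C10 and C11 are controlled by the E geometry of C10=C11 and the anti course of the addition (C1 on one face, H12 on the other), which places C20 cis to C9, and the absolute sense comes from C12, because only the rotamer with the silyloxy group pseudo-equatorial and H12 pseudo-axial, opposite to C1, can terminate by hydride shift. The step needs ionisation at C1 only, attack by C10=C11 and not by C5=C6, and migration of H12 and not of H2: the C12 oxygen is a bulky, weakly basic silyl ether held away from C1, the C2 and C9 oxygens are acylated and sit next to electron-poor carbons, the Z C13=C14 bridge holds C10 close to C1 whereas addition of C5=C6 is reversible and has no irreversible exit, and the C2 acetate makes a pinacol-type shift of H2 unproductive while at worst storing the cation reversibly as the cis-acetoxonium ion.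

Step 23
Reactants: 35 bicyclic C12 enone
Product: 36 12β allylic alcohol (12-epimer of the target; 12S)
Conditions: NaBH4, CeCl3·7H2O, MeOH, −78 → −40 °C
Reagents that add atoms: none
Why: Luche reduction gives clean 1,2-reduction of the enone, and hydride should arrive on the α face because the β face of ring A carries C15, C20 and C9, so the 12β alcohol is expected and C11 is no longer epimerisable after this step.

Step 24
Reactants: 36 12β allylic alcohol
Product: 37 12α chloroacetate (12R)
Conditions: ClCH2CO2H, PPh3, DIAD, toluene, 0 °C → rt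
Reagents that add atoms: chloroacetic acid, OC(=O)CCl
Why: Mitsunobu inversion, in which the allylic 12β-oxyphosphonium ion is displaced in an SN2 manner from the open α face by the small, acidic chloroacetate, SN2′ attack at C14 being blocked by quaternary C1 and the tertiary C8 hydroxyl being inert, which sets the 12R configuration of the target.

Step 25
Reactants: 37 12α chloroacetate
Product: 38 CNP0222085.1 (1S,2R,7S,8S,9R,10S,11R,12R,17R; 5Z)
Conditions: thiourea, NaHCO3, EtOH–THF, 55 °C
Reagents that add atoms: none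
Why: Chloroacetate cleavage with thiourea proceeds by S-alkylation and intramolecular acyl transfer, a pathway open only to the α-chloro ester, so the two acetates and the β-hydroxy lactone are not exposed to a hydrolytic base.

## Compound list

1 | neryl acetate | CC(C)=CCC/C(C)=C\COC(C)=O | starting material
2 | (2Z,6E)-8-hydroxy-3,7-dimethylocta-2,6-dien-1-yl acetate | OC/C(C)=C/CC/C(C)=C\COC(C)=O | intermediate
3 | (2Z)-5-[(2S,3S)-3-(hydroxymethyl)-3-methyloxiran-2-yl]-3-methylpent-2-en-1-yl acetate | OC[C@]1(C)O[C@H]1CC/C(C)=C\COC(C)=O | intermediate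
4 | (2Z,6R,7S)-6-(benzoyloxy)-7,8-dihydroxy-3,7-dimethyloct-2-en-1-yl acetate | OC[C@](C)(O)[C@H](OC(=O)c1ccccc1)CC/C(C)=C\COC(C)=O | intermediate
5 | (2Z,6R,7R)-6-(benzoyloxy)-7-hydroxy-3,7-dimethyl-8-oxooct-2-en-1-yl acetate | O=C[C@](C)(O)[C@H](OC(=O)c1ccccc1)CC/C(C)=C\COC(C)=O | intermediate
6 | (2Z,6R,7S)-6-(benzoyloxy)-7-hydroxy-3,7-dimethylnon-2-en-8-yn-1-yl acetate (alkynyl diester) | C#C[C@](C)(O)[C@H](OC(=O)c1ccccc1)CC/C(C)=C\COC(C)=O | intermediate
7 | (2Z,6R,7S)-3,7-dimethylnon-2-en-8-yne-1,6,7-triol | C#C[C@](C)(O)[C@H](O)CC/C(C)=C\CO | intermediate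
8 | (2Z)-5-[(4R,5S)-5-ethynyl-2,2,5-trimethyl-1,3-dioxolan-4-yl]-3-methylpent-2-en-1-ol | C#C[C@]1(C)OC(C)(C)O[C@@H]1CC/C(C)=C\CO | intermediate
9 | (2Z)-5-[(4R,5S)-5-ethynyl-2,2,5-trimethyl-1,3-dioxolan-4-yl]-3-methylpent-2-enal | C#C[C@]1(C)OC(C)(C)O[C@@H]1CC/C(C)=C\C=O | intermediate
10 | (4R)-4-benzyl-3-propanoyl-1,3-oxazolidin-2-one | CCC(=O)N1[C@H](Cc2ccccc2)COC1=O | starting material
11 | ethyl glyoxylate | CCOC(=O)C=O | starting material
12 | Z dibutylboron enolate of 10 | C/C=C(\OB(CCCC)CCCC)N1[C@H](Cc2ccccc2)COC1=O | intermediate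
13 | ethyl (2R,3R)-4-[(4R)-4-benzyl-2-oxo-1,3-oxazolidin-3-yl]-2-hydroxy-3-methyl-4-oxobutanoate | CCOC(=O)[C@H](O)[C@@H](C)C(=O)N1[C@H](Cc2ccccc2)COC1=O | intermediate
14 | (2R,3R)-2-hydroxy-3-methylbutanedioic acid | OC(=O)[C@H](O)[C@@H](C)C(=O)O | intermediate
15 | (2R)-2-[(2R,4R)-2-tert-butyl-5-oxo-1,3-dioxolan-4-yl]propanoic acid | OC(=O)[C@H](C)[C@H]1O[C@@H](C(C)(C)C)OC1=O | intermediate
16 | dilithio dianion of 15 (carboxylate and dioxolanone enolate) | [Li+].[Li+].[O-]C(=O)[C@H](C)C1=C([O-])O[C@H](C(C)(C)C)O1 | intermediate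
17 | aldol hydroxy acid (7S,8S,17R) | C#C[C@]1(C)OC(C)(C)O[C@@H]1CC/C(C)=C\[C@H](O)[C@]2([C@@H](C)C(=O)O)O[C@@H](C(C)(C)C)OC2=O | intermediate
18 | spiro dioxolanone γ-lactone (1S,2R,7S,8S,17R) | C#C[C@]1(C)OC(C)(C)O[C@@H]1CC/C(C)=C\[C@@H]2OC(=O)[C@H](C)[C@]23O[C@@H](C(C)(C)C)OC3=O | intermediate
19 | propargyl alcohol | C#CCO | starting material
20 | alkenylalane (dimethylaluminium alkoxide) | C[Al](C)OC/C(C)=C/[Al](C)C | intermediate
21 | (2E)-3-iodo-2-methylprop-2-en-1-ol | OC/C(C)=C/I | intermediate
22 | (2E)-3-iodo-2-methylprop-2-enal | O=C/C(C)=C/I | intermediate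
23 | methylzinc acetylide of 18 | C[Zn]C#C[C@]1(C)OC(C)(C)O[C@@H]1CC/C(C)=C\[C@@H]2OC(=O)[C@H](C)[C@]23O[C@@H](C(C)(C)C)OC3=O | intermediate
24 | C12 propargylic alcohol (12S) | I/C=C(C)/[C@@H](O)C#C[C@]1(C)OC(C)(C)O[C@@H]1CC/C(C)=C\[C@@H]2OC(=O)[C@H](C)[C@]23O[C@@H](C(C)(C)C)OC3=O | intermediate
25 | C12 triisopropylsilyl ether | I/C=C(C)/[C@@H](O[Si](C(C)C)(C(C)C)C(C)C)C#C[C@]1(C)OC(C)(C)O[C@@H]1CC/C(C)=C\[C@@H]2OC(=O)[C@H](C)[C@]23O[C@@H](C(C)(C)C)OC3=O | intermediate
26 | C8,C9 diol | I/C=C(C)/[C@@H](O[Si](C(C)C)(C(C)C)C(C)C)C#C[C@]1(C)OC(C)(C)O[C@@H]1CC/C(C)=C\[C@@H]2OC(=O)[C@H](C)[C@@]2(O)CO | intermediate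
27 | C9 aldehyde | I/C=C(C)/[C@@H](O[Si](C(C)C)(C(C)C)C(C)C)C#C[C@]1(C)OC(C)(C)O[C@@H]1CC/C(C)=C\[C@@H]2OC(=O)[C@H](C)[C@@]2(O)C=O | intermediate
28 | alkenylchromium dichloride derived from 27 | Cl[Cr](Cl)/C=C(C)/[C@@H](O[Si](C(C)C)(C(C)C)C(C)C)C#C[C@]1(C)OC(C)(C)O[C@@H]1CC/C(C)=C\[C@@H]2OC(=O)[C@H](C)[C@@]2(O)C=O | intermediate
29 | 14-membered 13-yne 8,9-diol, 1,2-acetonide | O[C@@H]1/C=C(C)/[C@@H](O[Si](C(C)C)(C(C)C)C(C)C)C#C[C@]2(C)OC(C)(C)O[C@@H]2CC/C(C)=C\[C@@H]3OC(=O)[C@H](C)[C@]31O | intermediate
30 | 14-membered 13-yne 1,2,8,9-tetraol | O[C@@H]1/C=C(C)/[C@@H](O[Si](C(C)C)(C(C)C)C(C)C)C#C[C@](C)(O)[C@H](O)CC/C(C)=C\[C@@H]2OC(=O)[C@H](C)[C@]21O | intermediate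
31 | 14-membered 13-yne 2,9-diacetate | CC(=O)O[C@@H]1/C=C(C)/[C@@H](O[Si](C(C)C)(C(C)C)C(C)C)C#C[C@](C)(O)[C@H](OC(C)=O)CC/C(C)=C\[C@@H]2OC(=O)[C@H](C)[C@]21O | intermediate
32 | 14-membered cembranoid lactone, precursor of the key step (5Z,10E,13Z) | CC(=O)O[C@@H]1/C=C(C)/[C@@H](O[Si](C(C)C)(C(C)C)C(C)C)/C=C\[C@](C)(O)[C@H](OC(C)=O)CC/C(C)=C\[C@@H]2OC(=O)[C@H](C)[C@]21O | intermediate
33 | C1–C14–C13 allyl cation | CC(=O)O[C@@H]1/C=C(C)/[C@@H](O[Si](C(C)C)(C(C)C)C(C)C)/C=C\[C+](C)[C@H](OC(C)=O)CC/C(C)=C\[C@@H]2OC(=O)[C@H](C)[C@]21O | intermediate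
34 | C12 silyloxocarbenium ion | CC(=O)O[C@@H]1[C@H]2[C@@H](C)C(=[O+][Si](C(C)C)(C(C)C)C(C)C)C=C[C@]2(C)[C@H](OC(C)=O)CC/C(C)=C\[C@@H]2OC(=O)[C@H](C)[C@]21O | intermediate
35 | bicyclic C12 enone, product of the key step | CC(=O)O[C@@H]1[C@H]2[C@@H](C)C(=O)C=C[C@]2(C)[C@H](OC(C)=O)CC/C(C)=C\[C@@H]2OC(=O)[C@H](C)[C@]21O | intermediate
36 | 12β allylic alcohol (12-epimer of the target) | CC(=O)O[C@@H]1[C@H]2[C@@H](C)[C@@H](O)C=C[C@]2(C)[C@H](OC(C)=O)CC/C(C)=C\[C@@H]2OC(=O)[C@H](C)[C@]21O | intermediate
37 | 12α chloroacetate | CC(=O)O[C@@H]1[C@H]2[C@@H](C)[C@H](OC(=O)CCl)C=C[C@]2(C)[C@H](OC(C)=O)CC/C(C)=C\[C@@H]2OC(=O)[C@H](C)[C@]21O | intermediate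
38 | CNP0222085.1 | CC(=O)O[C@@H]1[C@H]2[C@@H](C)[C@H](O)C=C[C@]2(C)[C@H](OC(C)=O)CC/C(C)=C\[C@@H]2OC(=O)[C@H](C)[C@]21O | target

## Step count

Total step count: 25
Longest linear sequence: 20 steps (steps 1–7, 11, 14–25)

## Steps most likely to fail

**Step 22.**
- **What may go wrong:** the cation may not be intercepted by the doubly deactivated C10=C11 alkene. Instead, the C12 silyl ether oxygen may close a 2,5-dihydrofuran onto C1, C12 may ionise to a pentadienyl cation, C5=C6 may add to C1, or a proton may be lost to give a triene.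
- **Idea of the fallback:** it keeps the C1–C10 bond but uses known chemistry. C10 is made the α-carbon of a silyl enol ether, a far stronger nucleophile than the alkene. Ring A is then closed by the Lewis-acid-mediated SN1 α-tert-alkylation of silyl enol ethers (Reetz-type alkylation).
- **Course of the fallback:** it sets out from tetraol 30 and rejoins the route at 36. MnO2 oxidises only the allylic C9 hydroxyl to the enone triol F1. Ac2O, pyridine and DMAP acetylate the remaining secondary hydroxyl to give the C2 acetate F2. Semihydrogenation as in step 21 gives the Z-alkene F3. Copper hydride 1,4-hydrosilylation (Cu(OAc)2, PhMe2SiH, and the DTBM-SEGPHOS enantiomer that leaves C20 anti to O12) gives the Z silyl enol ether F4 and sets C11 under ligand control. Catalytic InCl3 in CH2Cl2 ionises the C1 hydroxyl and C10 closes ring A to the bicyclic C9 ketone F5, in which C10 is α to the ketone and can settle in the trans-fused arrangement. Zn(BH4)2, chelated by O8 and O9, reduces the ketone to the C9 alcohol F6. Acetylation gives the diacetate silyl ether F7, and HF·pyridine then removes the silyl group to give 36.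

**Step 18.**
- **What may go wrong:** facial selectivity at the C9 aldehyde may be poor, because the two carbon substituents of C8 (C7 and C17) differ little in size.
- **Fallback:** C9 is set by a reagent-controlled reduction and no longer in the C–C bond formation. It sets out from 29 obtained as a mixture of C9 epimers. MnO2 oxidises the allylic alcohol to the macrocyclic enone F8. Corey–Bakshi–Shibata reduction follows with the (S)-methyl oxazaborolidine and catecholborane in toluene at −78 °C. The fully substituted C8 acts as the large group, and the reduction returns 29 with the 9R configuration.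

**Step 11.**
- **What may go wrong:** simple diastereoselectivity at C7 may be low, or partial retro-aldol equilibration may occur, so that both C7 epimers of the hydroxy acid form.
- **Fallback:** the lactone is closed stereoconvergently. It sets out from 15 and 9 and returns at 18. The aldol is stopped at the hydroxy acids, which are separated. Acid 17 is lactonised by acyl substitution as in step 11. The 7-epi hydroxy acid F9 is closed under Mitsunobu conditions (PPh3, DIAD, toluene, 0 °C), in which the carboxylate displaces the activated allylic C7 oxygen with inversion. Both epimers therefore end as 18.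

## Further compounds

F1 | step 22 | enone triol (C9 ketone, 13-yne) | O=C1/C=C(C)/[C@@H](O[Si](C(C)C)(C(C)C)C(C)C)C#C[C@](C)(O)[C@H](O)CC/C(C)=C\[C@@H]2OC(=O)[C@H](C)[C@]21O
F2 | step 22 | C2 acetate of F1 | O=C1/C=C(C)/[C@@H](O[Si](C(C)C)(C(C)C)C(C)C)C#C[C@](C)(O)[C@H](OC(C)=O)CC/C(C)=C\[C@@H]2OC(=O)[C@H](C)[C@]21O
F3 | step 22 | Z-alkene (13Z) from F2 | O=C1/C=C(C)/[C@@H](O[Si](C(C)C)(C(C)C)C(C)C)/C=C\[C@](C)(O)[C@H](OC(C)=O)CC/C(C)=C\[C@@H]2OC(=O)[C@H](C)[C@]21O
F4 | step 22 | Z silyl enol ether (C9 dimethylphenylsilyloxy, C9=C10) | C[Si](C)(c1ccccc1)O/C1=C\[C@@H](C)[C@@H](O[Si](C(C)C)(C(C)C)C(C)C)/C=C\[C@](C)(O)[C@H](OC(C)=O)CC/C(C)=C\[C@@H]2OC(=O)[C@H](C)[C@]21O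
F5 | step 22 | bicyclic C9 ketone | O=C1[C@H]2[C@@H](C)[C@@H](O[Si](C(C)C)(C(C)C)C(C)C)C=C[C@]2(C)[C@H](OC(C)=O)CC/C(C)=C\[C@@H]2OC(=O)[C@H](C)[C@]21O
F6 | step 22 | C9 alcohol | O[C@@H]1[C@H]2[C@@H](C)[C@@H](O[Si](C(C)C)(C(C)C)C(C)C)C=C[C@]2(C)[C@H](OC(C)=O)CC/C(C)=C\[C@@H]2OC(=O)[C@H](C)[C@]21O
F7 | step 22 | diacetate silyl ether | CC(=O)O[C@@H]1[C@H]2[C@@H](C)[C@@H](O[Si](C(C)C)(C(C)C)C(C)C)C=C[C@]2(C)[C@H](OC(C)=O)CC/C(C)=C\[C@@H]2OC(=O)[C@H](C)[C@]21O
F8 | step 18 | macrocyclic enone (C9 ketone, 1,2-acetonide) | O=C1/C=C(C)/[C@@H](O[Si](C(C)C)(C(C)C)C(C)C)C#C[C@]2(C)OC(C)(C)O[C@@H]2CC/C(C)=C\[C@@H]3OC(=O)[C@H](C)[C@]31O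
F9 | step 11 | 7-epi hydroxy acid | C#C[C@]1(C)OC(C)(C)O[C@@H]1CC/C(C)=C\[C@@H](O)[C@]2([C@@H](C)C(=O)O)O[C@@H](C(C)(C)C)OC2=O
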